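Start from what the midnight run leaves unaccounted for at 10.0 d: substrate 2.0 %, target 59.6 % and isomer of the product 27.2 % leave 11.2 % of the substrate charged unread. So look at a ratio of two species that are read, which that gap does not enter.

the same everywhere: substrate 0.050 M

| charge | reagent | remark | time |
|---|---|---|---|
| winter | 0.035 M | run made earlier |  |
| midnight | 0.079 M | run made earlier |  |
| flask | 0.0525 M |  | 15 d |

| run | time / d | isomer of the product / % | target / % | substrate / % |
|---|---|---|---|---|
| winter | 1.04 | 7.7 | 16.7 | 72.2 |
| winter | 3.00 | 12.2 | 27.5 | 54.0 |
| winter | 6.00 | 15.3 | 36.6 | 41.5 |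
| winter | 10.0 | 17.8 | 39.8 | 35.0 |
| midnight | 2.50 | 23.4 | 46.1 | 27.4 |
| midnight | 5.00 | 24.5 | 57.3 | 10.1 |
| midnight | 6.00 | 25.6 | 60.7 | 5.9 |
| midnight | 10.0 | 27.2 | 59.6 | 2.0 |

(standard deviation of a reading: 1 percentage point)

1. ratio of isomer of the product to target at 1.5 h
2. ratio of isomer of the product to target at 15 d

Turn the reagent first. By hand, more reagent speeds the consumption of substrate, and the ratio of isomer to target moves if reagent favours one route. Midnight has twice the reagent of winter, yet at 10.0 d the ratios read 0.456 and 0.447. Now turn the time. If one product fed the other, the ratio would drift. Winter reads 0.461 at its first point and midnight 0.508, a faint fall at best with a scatter of 1 percentage point per reading.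

So divide the rate of making isomer by the rate of making target: time drops out, and while that quotient stays fixed the ratio of the amounts formed equals it. Pooling the last readings gives, as a reading with their scatter, 0.453, the selectivity factor S, isomer gained per target gained. The new flask's 0.0525 M of reagent lies between the two runs, so my reckoning is S at both times, though 1.5 h comes before any reading and 15 d after the last. The forecast says 0.44 and 0.45, from “parallel formation with fixed selectivity”.

The flask gives 0.479 at 1.5 h and 0.438 at 15 d, against the read S of 0.453, and both forecast values stand within their margins.

    substrate + reagent → intermediate + released group (k = 1.60 × 10⁻⁴ /M/s)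
    intermediate ⇌ target (K = 6.40, k = 3.30 × 10⁻⁴ /s)
    intermediate ⇌ isomer of the product (K = 2.80, k = 1.60 × 10⁻⁴ /s)
    reagent ⇌ dormant form (K = 0.350, k = 3.60 × 10⁻⁴ /s)

In the flask, the half-life with which intermediate and target relax toward each other by this step alone, 0.505 h, is far shorter than 15 d. The flask's ratio at 1.5 h lies near the rate-constant ratio 0.485 (kinetic control), its ratio at 15 d near the equilibrium ratio 0.437 (thermodynamic control). Now take a second flask, the same but with 0.013 M of reagent, the limiting reagent there: S again gives a ratio of 0.453 of isomer to target. Computed, that flask holds target 16.3 % and isomer of the product 7.12 % beside substrate 74.1 %, a ratio of 0.438 at 15 d.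

The runs were computed on assumed constants, noise included.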